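**The runs.** Time is our axis here. At one temperature, we follow product in closed flasks of substrate and free catalyst up to 14 h.

| flask | substrate | free catalyst | time |
|---|---|---|---|
| dawn | 0.800 M | 0.0400 M |  |
| noon | 0.320 M | 0.0400 M |  |
| midnight | 0.400 M | 0.0400 M |  |
| winter | 0.800 M | 0.120 M |  |
| spring | 0.800 M | 0.0400 M | 42 h |

| run | time / h | [product] / M |
|---|---|---|
| dawn run | 0.56 | 0.159 |
| dawn run | 0.96 | 0.252 |
| dawn run | 1.6 | 0.374 |
| dawn run | 2.8 | 0.501 |
| dawn run | 4.8 | 0.581 |
| dawn run | 8.2 | 0.610 |
| dawn run | 14 | 0.644 |
| noon run | 0.56 | 0.144 |
| noon run | 0.96 | 0.184 |
| noon run | 1.6 | 0.208 |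
| noon run | 2.8 | 0.230 |
| noon run | 4.8 | 0.248 |
| noon run | 8.2 | 0.260 |
| noon run | 14 | 0.266 |
| midnight run | 0.56 | 0.150 |
| midnight run | 0.96 | 0.213 |
| midnight run | 1.6 | 0.255 |
| midnight run | 2.8 | 0.279 |
| midnight run | 4.8 | 0.309 |
| midnight run | 8.2 | 0.313 |
| midnight run | 14 | 0.314 |
| winter run | 0.56 | 0.776 |
| winter run | 0.96 | 0.784 |
| winter run | 1.6 | 0.791 |
| winter run | 2.8 | 0.796 |
| winter run | 4.8 | 0.791 |
| winter run | 8.2 | 0.795 |
| winter run | 14 | 0.796 |

(scatter of a reading: 0.006 M)

- Overall: substrate -> product, with free catalyst as catalyst.
- Constant volume, constant temperature.
- What is held in complexes is read along with the free species.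
- An order is taken over about fifteen percent of the charge, up and down.

- order of the initial rate in [substrate], near the charge of the dawn run, the rate being that where two percent of its substrate are product (one fixed amount of product, the same in the runs compared)
- order of the initial rate in [free catalyst], near the charge of the dawn run, the rate being that where two percent of its substrate are product
- the noon run starts with 0.480 M less of substrate than the dawn run, and with no product. Compared where both hold the same amount of substrate, once fifteen percent of what the noon run was charged with has turned into product, is the noon run faster, slower or alike (within a tenth)?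
- product in the spring run at 42 h, as a share of the substrate charged

**The puzzle.** At 14 h the dawn reading, taken from the charge, leaves c_substrate of 0.156 M. The winter run has the same substrate charge and its reading leaves 0.00400 M, so the dawn run keeps far more. A catalyst does not shift an equilibrium, so we do not read the dawn slowdown as one. We read it as loss of free catalyst with time, or catalyst deactivation.

**The shares.** Dawn, noon and midnight share one catalyst charge, 0.0400 M, while their substrate charges differ by a factor of 2.50. Yet at 14 h their product shares stand close: 80.5%, 83.1% and 78.5%. So we treat the slowdown like a first-order decay whose clock is catalyst lost, not hours. The mean of ln(charge/left) per catalyst charged in these runs, at 14 h, reads 41.3 M⁻¹. We call this the catalyst reach: the logarithmic drop in substrate per molar of free catalyst charged.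

**Our reckoning.** The spring run has the dawn charge, so the reach read at 14 h gives 1.65 e-foldings and a product share of 80.8%. The dawn readings rose by 0.0340 M over their last interval, more than the scatter. We therefore expect a small correction upward at 42 h.

**The forecast.** It gives orders of −0.4 in substrate and 2 in catalyst, and calls the noon run faster. It puts the spring run at 85%, within 81% to 90%, which is above our figure. Its ground: “the catalyst dies with time, and there is no true equilibrium”.

**The result.** The spring run gives 82.2% at 42 h, above our 80.8% and below the forecast's 85%. The orders are −0.36 in substrate and 2.0 in free catalyst, and the noon run is faster.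

    free catalyst + substrate ⇌ catalyst-substrate complex, settled at all times (2.860 M⁻¹)
    catalyst-substrate complex + free catalyst → product + 2 free catalyst (921.6 M⁻¹ h⁻¹)
    2 free catalyst → 2 spent catalyst (29.09 M⁻¹ h⁻¹)

**The reach again.** Where two percent of the dawn substrate has turned, the rate is 2.9 M h⁻¹ in the winter run against 0.31 M h⁻¹ in the dawn run. Worked back, the spring run's own reach at 42 h is 43.2 M⁻¹. Our reach of 41.3 M⁻¹, applied to the winter charge of 0.120 M, gives 0.00566 M of substrate, against 0.00400 M from the winter reading at 14 h, a gap smaller than the scatter of 0.006 M.

(The readings are calculated with made-up constants, and the scatter is random.)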